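The runs stem from a simulated flask on assumed constants; scatter was added.

The time of reading means little until it is set against a second time, which I called the chain time: the time constant of free monomer going into chains, taken as pseudo-first-order and read from the first reading of a run. The ratio of these two times was what I meant to compare between flasks of nearby loading.

| setting | north-west | east | south | dawn | dusk |
|---|---|---|---|---|---|
| free monomer | 0.050 M | 0.050 M | 0.050 M | 0.050 M | 0.050 M |
| initiator | 5.6 mol% | 9.3 mol% | 17 mol% | 4.9 mol% | 15 mol% |
| remark | run made earlier | run made earlier | run made earlier |  |  |
| time |  |  |  | 40 min | 10 min |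

| run | time / min | monomer in chains / % |
|---|---|---|
| north-west | 4.00 | 12.0 |
| north-west | 10.0 | 26.1 |
| north-west | 20.0 | 41.6 |
| north-west | 30.0 | 49.6 |
| north-west | 40.0 | 53.5 |
| east | 3.00 | 12.9 |
| east | 6.00 | 23.2 |
| east | 12.0 | 37.1 |
| east | 20.0 | 49.4 |
| east | 40.0 | 60.9 |
| south | 4.00 | 20.8 |
| south | 10.0 | 42.1 |
| south | 20.0 | 59.3 |
| south | 30.0 | 66.3 |
| south | 40.0 | 70.6 |

(each reading ± 0.5 percentage points)



1. the flask that ends with the higher amount of monomer in chains, in percent of the free monomer charged, or "neither" when 2 percentage points or less lies between them (dawn / dusk / neither)
2. final monomer in chains, as a percentage of the free monomer charged, in dawn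
3. final monomer in chains, as a percentage of the free monomer charged, in dusk

I assumed that growing radical sits in a steady state, made as initiator breaks and lost in pairs, so that at the same charge of free monomer the chain time goes inversely as the square root of the loading. The runs allow this. The north-west run reads 31.3 min and the south run 17.2 min, a ratio of 1.82, while the square root of their loadings gives 1.74.

On the north-west run, the 40 min of dawn then corresponds to 37.4 min, and on the south run the 10 min of dusk to 9.39 min. This is the matched time: the time of reading multiplied by the square root of the flask's loading over the run's, the moment at which the run has the same ratio of the two times. Interpolating between readings, I got 52.5% for dawn and 39.9% for dusk.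

The forecast, holding that “each approaches a plateau roughly exponentially”, named dawn, with 51.3% and 40.2%. That puts dawn a little lower than my figure and dusk a little higher.

The flasks put dawn higher, with 51.7% of monomer in chains in dawn and 39.9% in dusk.

    free monomer + monomer in chains → side product (k = 0.00900 M⁻¹ s⁻¹)
    initiator → 2 initiating radical (k = 3.40 × 10⁻⁵ s⁻¹)
    2 growing radical → dead chain (k = 8.00 × 10⁶ M⁻¹ s⁻¹)
    free monomer + growing radical → monomer in chains + growing radical, rate k4*[growing radical]*[free monomer] (k = 5500 M⁻¹ s⁻¹)
    free monomer + initiating radical → growing radical + monomer in chains (k = 3.20 × 10⁵ M⁻¹ s⁻¹)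

In dusk at 10.0 min, the half-life of free monomer by the path into chains was 12 min, as it had been at 4.19 min, and at 10.0 min it was shorter than the 64 min by the path to side product. Growing radical in dusk stood at 1.78 × 10⁻⁷ M after 5.00 min and 1.77 × 10⁻⁷ M after 10.0 min, nearly level, as I had assumed in reckoning the matched time of 9.39 min.

Dusk left until 40 min has a matched time of 37.6 min on the south run, which gives 69.6% of monomer in chains. The computed flask holds 68.5% of monomer in chains.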